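**Strategy.** The route rests on cutting the C5–C1' bond between ring A of the 2,3-dihydrobenzofuran and the propane-1,2-diol chain. C2' (CH3, H, OH) is the stereocentre of (S)-lactic acid, and C5 sits para to O1, where a bromine can be exchanged for lithium. In one operation the C5 aryllithium adds to (S)-2-(tert-butyldiphenylsilyloxy)propanal under Felkin–Anh control, joining the complete trans-(2S,3S) core to the complete side chain and setting C1' (R), anti to the silyloxy group. The precursor is the (2S,3S)-5-bromo-7-methoxy-3-methyl-2-aryl-2,3-dihydrobenzofuran whose ring C phenol is a triisopropylsilyl ether, so that one fluoride treatment ends the synthesis.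

Key step: step 12

Numbering: O1, C2, C3, C3a, C4–C7, C7a for the dihydrobenzofuran (ring A = fused benzene ring, ring B = dihydrofuran ring, ring C = 2-aryl group); C1'–C3' for the side chain. The target is (2S,3S,1'R,2'S): 2,3-trans and 1',2'-anti.

Remark: the benzylide of thiolane 7 is assumed to show the same facial preference towards the o-quinone methide as towards aldehydes, where the (2S,5S)-sulfide is taken to give R-configured aryl-bearing epoxide carbons, which corresponds to 2S here; if the sense proved opposite, the mirror-image sulfide would be made in the same way from the enantiomeric diol.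

**Route**

Step 1
Reactants: 1 3-hydroxy-4,5-dimethoxybenzaldehyde
Product: 2 3,4-dimethoxy-5-[(triisopropylsilyl)oxy]benzaldehyde
Conditions: i-Pr3SiCl, imidazole, DMF, rt
Reagents that add atoms: chlorotriisopropylsilane, CC(C)[Si](Cl)(C(C)C)C(C)C
Why: Imidazole-promoted O-silylation of the only hydroxyl group; the hindered aryl triisopropylsilyl ether tolerates the hydride, carbonate and organolithium steps ahead and falls to fluoride together with the side-chain silyl ether at the end, so no hydrogenolysis is needed near the benzylic C2–O1 and C1'–O bonds.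

Step 2
Reactants: 2 3,4-dimethoxy-5-[(triisopropylsilyl)oxy]benzaldehyde
Product: 3 {3,4-dimethoxy-5-[(triisopropylsilyl)oxy]phenyl}methanol
Conditions: NaBH4, MeOH, 0 °C
Reagents that add atoms: none
Why: Borohydride 1,2-reduction of the aromatic aldehyde to the primary benzylic alcohol, to which the aryl silyl ether and the methyl ethers are inert.

Step 3
Reactants: 3 {3,4-dimethoxy-5-[(triisopropylsilyl)oxy]phenyl}methanol
Product: 4 [5-(bromomethyl)-2,3-dimethoxyphenoxy]triisopropylsilane
Conditions: CBr4, PPh3, CH2Cl2, 0 °C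
Reagents that add atoms: tetrabromomethane, BrC(Br)(Br)Br
Why: Appel reaction, in which the alcohol is activated by PPh3/CBr4 and displaced by bromide under neutral conditions that spare the silyl ether, giving a reactive benzylic bromide that is used at once.

Step 4
Reactants: 5 (2R,5R)-hexane-2,5-diol
Product: 6 (2R,5R)-hexane-2,5-diyl dimethanesulfonate
Conditions: MsCl, Et3N, CH2Cl2, 0 °C
Reagents that add atoms: methanesulfonyl chloride, CS(=O)(=O)Cl
Why: Mesylation takes place at oxygen only, so both C–O bonds and both R stereocentres are left untouched.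

Step 5
Reactants: 6 (2R,5R)-hexane-2,5-diyl dimethanesulfonate
Product: 7 (2S,5S)-2,5-dimethylthiolane
Conditions: Na2S·9H2O, EtOH, rt
Reagents that add atoms: sodium sulfide, [Na+].[Na+].[S-2]
Why: Two successive SN2 displacements of mesylate by sulfide, the second closing the five-membered ring, each with inversion, so the (2R,5R)-dimesylate gives the twofold-symmetric (2S,5S)-thiolane.

Step 6
Reactants: 4 [5-(bromomethyl)-2,3-dimethoxyphenoxy]triisopropylsilane; 7 (2S,5S)-2,5-dimethylthiolane
Product: 8 (2S,5S)-1-{3,4-dimethoxy-5-[(triisopropylsilyl)oxy]benzyl}-2,5-dimethylthiolan-1-ium tetrafluoroborate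
Conditions: NaBF4, CH2Cl2–H2O, rt
Reagents that add atoms: sodium tetrafluoroborate, [Na+].F[B-](F)(F)F
Why: S-Alkylation of the sulfide by the activated benzylic bromide (sulfonium salt formation), made irreversible by exchange of bromide for non-nucleophilic tetrafluoroborate; the two lone pairs of 7 are equivalent by symmetry, so a single salt results.

Step 7
Reactants: 9 5-bromo-2-hydroxy-3-methoxybenzaldehyde
Product: 10 4-bromo-2-(1-hydroxyethyl)-6-methoxyphenol (racemic)
Conditions: MeMgBr (2.5 equiv), THF, 0 °C; aq NH4Cl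
Reagents that add atoms: methylmagnesium bromide, C[Mg]Br
Why: Grignard addition to the aldehyde after deprotonation of the phenol by the first equivalent; MeMgBr does not exchange with the aryl bromide at 0 °C, and the racemic carbinol centre is erased later when the benzylic carbon becomes trigonal.

Step 8
Reactants: 10 4-bromo-2-(1-hydroxyethyl)-6-methoxyphenol (racemic)
Product: 12 4-bromo-2-methoxy-6-[1-(4-methylbenzenesulfonyl)ethyl]phenol (racemic), via benzylic cation 11 (not isolated)
Conditions: p-TolSO2Na, HCO2H–H2O, rt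
Reagents that add atoms: sodium 4-methylbenzenesulfinate, Cc1ccc(cc1)S(=O)[O-].[Na+]
Why: Acid-promoted SN1 substitution, in which the protonated benzylic hydroxyl leaves as water to give cation 11, stabilised by the ortho hydroxyl group, and the sulfinate captures it at sulfur to give a stable sulfone that carbonate base can later open to the reactive o-quinone methide.

Step 9
Reactants: 12 4-bromo-2-methoxy-6-[1-(4-methylbenzenesulfonyl)ethyl]phenol (racemic); 8 (2S,5S)-1-{3,4-dimethoxy-5-[(triisopropylsilyl)oxy]benzyl}-2,5-dimethylthiolan-1-ium tetrafluoroborate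
Product: 16 (2S,3S)-5-bromo-2-{3,4-dimethoxy-5-[(triisopropylsilyl)oxy]phenyl}-7-methoxy-3-methyl-2,3-dihydro-1-benzofuran, via o-quinone methide 13 (not isolated), via sulfonium ylide 14 (not isolated), via betaine 15 (not isolated)
Conditions: Cs2CO3 (3 equiv), CH2Cl2, 0 °C to rt
Reagents that add atoms: none
Why: Formal [4+1] annulation (Michael-initiated ring closure) of a sulfonium ylide with an o-quinone methide: carbonate releases 13 from the phenoxide of 12 by 1,4-elimination of sulfinate and ylide 14 from 8, conjugate addition of 14 to the exocyclic carbon of 13 gives betaine 15, and the phenoxide displaces the sulfide at the benzylic carbon with inversion (5-exo-tet) to close ring B; the (2S,5S)-thiolane exposes one face of the ylide carbon, which should set C2 as S, and the approach that keeps the ring C aryl group and the methyl group apart sets C3 as S, i.e. trans.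

Step 10
Reactants: 17 ethyl (2S)-2-hydroxypropanoate (ethyl (S)-lactate)
Product: 18 ethyl (2S)-2-[(tert-butyldiphenylsilyl)oxy]propanoate
Conditions: t-BuPh2SiCl, imidazole, DMF, rt
Reagents that add atoms: tert-butyl(chloro)diphenylsilane, CC(C)(C)[Si](Cl)(c1ccccc1)c1ccccc1
Why: O-Silylation of the secondary alcohol breaks no bond to the stereocentre; the bulky, poorly coordinating tert-butyldiphenylsilyl group is chosen for the non-chelation control needed in step 12.

Step 11
Reactants: 18 ethyl (2S)-2-[(tert-butyldiphenylsilyl)oxy]propanoate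
Product: 20 (2S)-2-[(tert-butyldiphenylsilyl)oxy]propanal, via aluminium hemiacetal 19 (not isolated)
Conditions: i-Bu2AlH (1.1 equiv), CH2Cl2, −78 °C; MeOH, then aq KNa tartrate
Reagents that add atoms: none
Why: Partial ester reduction by one equivalent of i-Bu2AlH at −78 °C stops at aluminium hemiacetal 19 and releases the aldehyde only on work-up; the neutral tartrate work-up and immediate use protect the α-stereocentre from epimerisation.

Step 12
Reactants: 16 (2S,3S)-5-bromo-2-{3,4-dimethoxy-5-[(triisopropylsilyl)oxy]phenyl}-7-methoxy-3-methyl-2,3-dihydro-1-benzofuran; 20 (2S)-2-[(tert-butyldiphenylsilyl)oxy]propanal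
Product: 22 (1R,2S)-2-[(tert-butyldiphenylsilyl)oxy]-1-[(2S,3S)-2-{3,4-dimethoxy-5-[(triisopropylsilyl)oxy]phenyl}-7-methoxy-3-methyl-2,3-dihydro-1-benzofuran-5-yl]propan-1-ol, via aryllithium 21 (not isolated)
Conditions: t-BuLi (2.0 equiv), THF, −78 °C; then 20, −78 °C; aq NH4Cl
Reagents that add atoms: none
Why: Bromine–lithium exchange at C5 with two equivalents of t-BuLi at −78 °C (the second equivalent destroys the t-BuBr formed) gives aryllithium 21, which adds to the carbonyl group of 20 in a polar 1,2-addition; the closest known reaction type is the Felkin–Anh addition of aryllithium and aryl Grignard reagents to O-silylated lactaldehydes. No ring is closed, and the only skeletal bond formed is C5–C1'. The new C1' stereocentre is controlled by the C2' stereocentre of the aldehyde: in the polar Felkin–Anh transition state the C2'–OSi bond stands perpendicular to the carbonyl plane and anti to the incoming aryl group, which passes the hydrogen and not the methyl group, giving the 1'R,2'S (anti) carbinol. The step needs non-chelation facial selectivity, which the bulky and weakly Lewis-basic tert-butyldiphenylsilyl ether, lithium as counter-ion and THF as donor solvent should secure, and it needs exchange to outrun deprotonation at the benzylic C2 and C3 positions, which the low temperature and the high rate of exchange with t-BuLi should secure. The distant ring stereocentres should not influence the facial course, so any 1'-epimer and any adduct of the minor enantiomer of the core are diastereomers of 22 that can be removed here by chromatography.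

Step 13
Reactants: 22 (1R,2S)-2-[(tert-butyldiphenylsilyl)oxy]-1-[(2S,3S)-2-{3,4-dimethoxy-5-[(triisopropylsilyl)oxy]phenyl}-7-methoxy-3-methyl-2,3-dihydro-1-benzofuran-5-yl]propan-1-ol
Product: 23 (1R,2S)-1-[(2S,3S)-2-(3-hydroxy-4,5-dimethoxyphenyl)-7-methoxy-3-methyl-2,3-dihydro-1-benzofuran-5-yl]propane-1,2-diol
Conditions: Bu4NF, AcOH, THF, 0 °C to rt
Reagents that add atoms: none
Why: Fluoride-induced cleavage of both Si–O bonds (desilylation) in one operation; buffering with acetic acid keeps the medium near neutral, so neither the benzylic C1' carbinol nor the benzylic C2–O1 ether is put at risk and no stereocentre is touched.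

**Compound list**

1 | 3-hydroxy-4,5-dimethoxybenzaldehyde | COc1cc(C=O)cc(O)c1OC | starting material
2 | 3,4-dimethoxy-5-[(triisopropylsilyl)oxy]benzaldehyde | COc1cc(C=O)cc(O[Si](C(C)C)(C(C)C)C(C)C)c1OC | intermediate
3 | {3,4-dimethoxy-5-[(triisopropylsilyl)oxy]phenyl}methanol | COc1cc(CO)cc(O[Si](C(C)C)(C(C)C)C(C)C)c1OC | intermediate
4 | [5-(bromomethyl)-2,3-dimethoxyphenoxy]triisopropylsilane | COc1cc(CBr)cc(O[Si](C(C)C)(C(C)C)C(C)C)c1OC | intermediate
5 | (2R,5R)-hexane-2,5-diol | C[C@@H](O)CC[C@@H](C)O | starting material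
6 | (2R,5R)-hexane-2,5-diyl dimethanesulfonate | C[C@@H](OS(C)(=O)=O)CC[C@@H](C)OS(C)(=O)=O | intermediate
7 | (2S,5S)-2,5-dimethylthiolane | C[C@H]1CC[C@H](C)S1 | intermediate
8 | (2S,5S)-1-{3,4-dimethoxy-5-[(triisopropylsilyl)oxy]benzyl}-2,5-dimethylthiolan-1-ium tetrafluoroborate | C[C@H]1CC[C@H](C)[S+]1Cc1cc(OC)c(OC)c(O[Si](C(C)C)(C(C)C)C(C)C)c1.F[B-](F)(F)F | intermediate
9 | 5-bromo-2-hydroxy-3-methoxybenzaldehyde | COc1cc(Br)cc(C=O)c1O | starting material
10 | 4-bromo-2-(1-hydroxyethyl)-6-methoxyphenol (racemic) | COc1cc(Br)cc(C(C)O)c1O | intermediate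
11 | 1-(5-bromo-2-hydroxy-3-methoxyphenyl)ethylium formate (benzylic cation) | COc1cc(Br)cc([CH+]C)c1O.[O-]C=O | intermediate (not isolated)
12 | 4-bromo-2-methoxy-6-[1-(4-methylbenzenesulfonyl)ethyl]phenol (racemic) | COc1cc(Br)cc(C(C)S(=O)(=O)c2ccc(C)cc2)c1O | intermediate
13 | 4-bromo-6-ethylidene-2-methoxycyclohexa-2,4-dien-1-one (o-quinone methide) | COC1=CC(Br)=CC(=CC)C1=O | intermediate (not isolated)
14 | {3,4-dimethoxy-5-[(triisopropylsilyl)oxy]phenyl}[(2S,5S)-2,5-dimethylthiolan-1-ium-1-yl]methanide (sulfonium ylide) | C[C@H]1CC[C@H](C)[S+]1[CH-]c1cc(OC)c(OC)c(O[Si](C(C)C)(C(C)C)C(C)C)c1 | intermediate (not isolated)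
15 | 4-bromo-2-[(1R,2S)-1-{3,4-dimethoxy-5-[(triisopropylsilyl)oxy]phenyl}-1-[(2S,5S)-2,5-dimethylthiolan-1-ium-1-yl]propan-2-yl]-6-methoxyphenolate (betaine) | COc1cc(Br)cc([C@H](C)[C@H](c2cc(OC)c(OC)c(O[Si](C(C)C)(C(C)C)C(C)C)c2)[S+]2[C@@H](C)CC[C@@H]2C)c1[O-] | intermediate (not isolated)
16 | (2S,3S)-5-bromo-2-{3,4-dimethoxy-5-[(triisopropylsilyl)oxy]phenyl}-7-methoxy-3-methyl-2,3-dihydro-1-benzofuran | COc1cc([C@H]2Oc3c(OC)cc(Br)cc3[C@@H]2C)cc(O[Si](C(C)C)(C(C)C)C(C)C)c1OC | intermediate
17 | ethyl (2S)-2-hydroxypropanoate | CCOC(=O)[C@H](C)O | starting material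
18 | ethyl (2S)-2-[(tert-butyldiphenylsilyl)oxy]propanoate | CCOC(=O)[C@H](C)O[Si](c1ccccc1)(c1ccccc1)C(C)(C)C | intermediate
19 | [(2S)-2-[(tert-butyldiphenylsilyl)oxy]-1-ethoxypropoxy]bis(2-methylpropyl)alumane (aluminium hemiacetal, both C1 epimers) | CCOC(O[Al](CC(C)C)CC(C)C)[C@H](C)O[Si](c1ccccc1)(c1ccccc1)C(C)(C)C | intermediate (not isolated)
20 | (2S)-2-[(tert-butyldiphenylsilyl)oxy]propanal | O=C[C@H](C)O[Si](c1ccccc1)(c1ccccc1)C(C)(C)C | intermediate
21 | [(2S,3S)-2-{3,4-dimethoxy-5-[(triisopropylsilyl)oxy]phenyl}-7-methoxy-3-methyl-2,3-dihydro-1-benzofuran-5-yl]lithium (aryllithium) | COc1cc([C@H]2Oc3c(OC)cc([Li])cc3[C@@H]2C)cc(O[Si](C(C)C)(C(C)C)C(C)C)c1OC | intermediate (not isolated)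
22 | (1R,2S)-2-[(tert-butyldiphenylsilyl)oxy]-1-[(2S,3S)-2-{3,4-dimethoxy-5-[(triisopropylsilyl)oxy]phenyl}-7-methoxy-3-methyl-2,3-dihydro-1-benzofuran-5-yl]propan-1-ol | COc1cc([C@H]2Oc3c(OC)cc([C@@H](O)[C@H](C)O[Si](c4ccccc4)(c4ccccc4)C(C)(C)C)cc3[C@@H]2C)cc(O[Si](C(C)C)(C(C)C)C(C)C)c1OC | intermediate
23 | (1R,2S)-1-[(2S,3S)-2-(3-hydroxy-4,5-dimethoxyphenyl)-7-methoxy-3-methyl-2,3-dihydro-1-benzofuran-5-yl]propane-1,2-diol | COc1cc([C@H]2Oc3c(OC)cc([C@@H](O)[C@H](C)O)cc3[C@@H]2C)cc(O)c1OC | target

**Step count and risks**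

Total step count: 13. Longest linear sequence: 7 steps (1 → 2 → 3 → 4 → 8 → 16 → 22 → 23; steps 1, 2, 3, 6, 9, 12 and 13).

Steps most likely to fail:

Step 9. What may go wrong:
- incomplete facial discrimination at the ylide carbon, lowering the enantiomeric purity of the core;
- loss of trans selectivity in the conjugate addition;
- tautomerisation or self-addition of the methyl-substituted o-quinone methide;
- benzyl transfer from the sulfonium salt to phenoxide or sulfinate before the ylide has formed.

The fallback sets out from 9 and 2 and returns at 16. Wittig methylenation of 9 (Ph3PCH3Br, KOt-Bu, THF) gives 4-bromo-2-ethenyl-6-methoxyphenol F1. Phenol-directed, branched-selective rhodium-catalysed hydroacylation of F1 with aldehyde 2 ([Rh(cod)(OMe)]2, bis(dicyclohexylphosphino)methane, K3PO4, THF) gives racemic 2-(5-bromo-2-hydroxy-3-methoxyphenyl)-1-{3,4-dimethoxy-5-[(triisopropylsilyl)oxy]phenyl}propan-1-one F2. Asymmetric hydrogenation with dynamic kinetic resolution of the base-labile α-aryl centre (RuCl2[(R)-xylBINAP][(R)-DAIPEN], KOt-Bu, i-PrOH, H2) should give (1S,2S)-2-(5-bromo-2-hydroxy-3-methoxyphenyl)-1-{3,4-dimethoxy-5-[(triisopropylsilyl)oxy]phenyl}propan-1-ol F3. Acid-mediated ring closure through the ring C benzylic cation (catalytic TsOH, CH2Cl2), in which the phenol adds trans to the C3 methyl group whatever the carbinol configuration, returns 16.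

Step 12. What may go wrong:
- insufficient Felkin–Anh facial selectivity, giving a large share of the 1'S epimer;
- enolisation or α-epimerisation of aldehyde 20 by the basic aryllithium;
- protonation of 21 in place of addition.

The fallback sets out from 16 and 18 and returns at 23. Ester 18 is converted with MeNHOMe·HCl and i-PrMgCl (THF, −20 °C) into (2S)-2-[(tert-butyldiphenylsilyl)oxy]-N-methoxy-N-methylpropanamide F4 (a Weinreb amide). Aryllithium 21, made from 16 as in step 12, is acylated by F4 to give (2S)-2-[(tert-butyldiphenylsilyl)oxy]-1-[(2S,3S)-2-{3,4-dimethoxy-5-[(triisopropylsilyl)oxy]phenyl}-7-methoxy-3-methyl-2,3-dihydro-1-benzofuran-5-yl]propan-1-one F5. Bu4NF buffered with AcOH removes both silyl groups to give (2S)-2-hydroxy-1-[(2S,3S)-2-(3-hydroxy-4,5-dimethoxyphenyl)-7-methoxy-3-methyl-2,3-dihydro-1-benzofuran-5-yl]propan-1-one F6. Reduction of F6 with Zn(BH4)2 (Et2O, −20 °C) through the five-membered zinc chelate of the α-hydroxy ketone, with hydride delivered to the face away from the methyl group, should give the anti-diol 23 directly.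

Step 8. What may go wrong:
- loss of a proton from the benzylic cation to give the 2-vinylphenol, followed by acid-catalysed oligomerisation;
- Friedel–Crafts self-alkylation of the electron-rich phenol by the cation;
- attack of the sulfinate through oxygen in place of sulfur, so that little sulfone is obtained.

The fallback sets out from 9 and returns at 16. Acylation of 9 with Boc2O (catalytic DMAP, i-Pr2NEt, CH2Cl2) gives tert-butyl 4-bromo-2-formyl-6-methoxyphenyl carbonate F7. MeMgBr (THF, −78 °C) then turns F7, by carbonyl addition, carbonate transfer and elimination on warming, into o-quinone methide 13 in the flask. This is trapped by ylide 14 (preformed from 8 with LiN(SiMe3)2 at −78 °C) and closes through 15 to 16 as in step 9.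

Further compounds

F1 | step 9 | 4-bromo-2-ethenyl-6-methoxyphenol | COc1cc(Br)cc(C=C)c1O
F2 | step 9 | 2-(5-bromo-2-hydroxy-3-methoxyphenyl)-1-{3,4-dimethoxy-5-[(triisopropylsilyl)oxy]phenyl}propan-1-one (racemic) | COc1cc(C(=O)C(C)c2cc(Br)cc(OC)c2O)cc(O[Si](C(C)C)(C(C)C)C(C)C)c1OC
F3 | step 9 | (1S,2S)-2-(5-bromo-2-hydroxy-3-methoxyphenyl)-1-{3,4-dimethoxy-5-[(triisopropylsilyl)oxy]phenyl}propan-1-ol | COc1cc([C@@H](O)[C@@H](C)c2cc(Br)cc(OC)c2O)cc(O[Si](C(C)C)(C(C)C)C(C)C)c1OC
F4 | step 12 | (2S)-2-[(tert-butyldiphenylsilyl)oxy]-N-methoxy-N-methylpropanamide | CON(C)C(=O)[C@H](C)O[Si](c1ccccc1)(c1ccccc1)C(C)(C)C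
F5 | step 12 | (2S)-2-[(tert-butyldiphenylsilyl)oxy]-1-[(2S,3S)-2-{3,4-dimethoxy-5-[(triisopropylsilyl)oxy]phenyl}-7-methoxy-3-methyl-2,3-dihydro-1-benzofuran-5-yl]propan-1-one | COc1cc([C@H]2Oc3c(OC)cc(C(=O)[C@H](C)O[Si](c4ccccc4)(c4ccccc4)C(C)(C)C)cc3[C@@H]2C)cc(O[Si](C(C)C)(C(C)C)C(C)C)c1OC
F6 | step 12 | (2S)-2-hydroxy-1-[(2S,3S)-2-(3-hydroxy-4,5-dimethoxyphenyl)-7-methoxy-3-methyl-2,3-dihydro-1-benzofuran-5-yl]propan-1-one | COc1cc([C@H]2Oc3c(OC)cc(C(=O)[C@H](C)O)cc3[C@@H]2C)cc(O)c1OC
F7 | step 8 | tert-butyl 4-bromo-2-formyl-6-methoxyphenyl carbonate | COc1cc(Br)cc(C=O)c1OC(=O)OC(C)(C)C
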